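**Retrosynthetic overview**

1. The target is 7α-acetoxy-labda-8(17),12E,14-trien-19-oic acid. The acetate, the free C19 acid (from its methyl ester), the (E)-12,14-diene (two Wittig olefinations on a C12 aldehyde), the 7α-oxygen (allylic oxidation of the 8(17)-methylene) and C17 (methylenation of a C8 ketone) lead back to the bicyclic keto diester 14.
2. The strategy rests on two features: the C20 methyl on C10 is a methylene plus one hydrogen atom, and C9 is β to the C12 carbonyl. The C9–C10 bond of ring B is therefore cut as a tertiary C10 radical, made by hydrogen-atom transfer to a C10=C20 methylene, adding 6-exo to C9 of an (E)-4-oxo-2-enoate attached to C5 (13 → 14).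
3. Ring A comes from methyl 3-oxocyclohex-1-ene-1-carboxylate. Asymmetric conjugate reduction with allylation of the regiodefined enolate sets C5, the C10 ketone becomes the methylene, and only then is the C4 ester enolate methylated anti to the C5 chain (axial C19 ester). The allyl group is converted to the oxo-enoate through an aldehyde and a propiolate adduct.
4. Ring order: A (present in 1), then B (step 8). No protecting groups are used.

Key step: step 8

Remark: labdane numbering and α/β descriptors (C20 methyl β) are used for all intermediates; C4 is made quaternary after C5 because a C5 substituent introduced next to a finished Me/CO2Me centre would meet no useful facial bias.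

**Route**

Step 1
Reactants: 1 methyl 3-oxocyclohex-1-ene-1-carboxylate; 2 allyl bromide
Product: 4 methyl (1R,2S)-3-oxo-2-(prop-2-en-1-yl)cyclohexane-1-carboxylate, via bis(enoxy)diphenylsilane 3 (not isolated)
Conditions: CuCl (5 mol%), NaOt-Bu (5 mol%), p-Tol-BINAP (5 mol%, the antipode that gives 1R), Ph2SiH2 (0.55 equiv), toluene, −20 °C; then TBAT (1.2 equiv), 2 (3 equiv), THF, 0 °C → rt; minor 2,3-cis isomer removed by chromatography
Reagents that add atoms: allyl bromide (2), C=CCBr
Why: Asymmetric copper hydride 1,4-reduction (conjugate hydrosilylation) places hydride on C4, β to the ketone, and gives the regiodefined C5=C10 silyl enol ether; the fluoride-released enolate is then allylated at C5 anti to the C4 ester (trans, also the more stable isomer), so the catalyst-set C4 centre fixes the absolute configuration of C5.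

Step 2
Reactants: 4 methyl (1R,2S)-3-oxo-2-(prop-2-en-1-yl)cyclohexane-1-carboxylate
Product: 5 methyl (1R,2S)-3-methylidene-2-(prop-2-en-1-yl)cyclohexane-1-carboxylate
Conditions: Zn, CH2Br2, TiCl4, THF, 0 °C (pre-formed reagent); then 4, CH2Cl2, rt
Reagents that add atoms: dibromomethane, BrCBr
Why: Takai–Lombardo methylenation is non-basic and ester-tolerant, so the C10 ketone is converted to the methylene without epimerising C5, which at this stage is the only carrier of absolute configuration.

Step 3
Reactants: 5 methyl (1R,2S)-3-methylidene-2-(prop-2-en-1-yl)cyclohexane-1-carboxylate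
Product: 7 methyl (1S,2R)-1-methyl-3-methylidene-2-(prop-2-en-1-yl)cyclohexane-1-carboxylate, via lithium ester enolate 6 (not isolated)
Conditions: LDA (1.2 equiv), THF, −78 °C; MeI (2 equiv), −78 → −20 °C
Reagents that add atoms: iodomethane, CI
Why: Ester enolate alkylation: allylic 1,3-strain with the enolate oxygens and with the C10 methylene holds the C5 allyl group axial, so iodomethane should add to C4 from the opposite (α) face, which leaves the ester cis to the chain as the axial C19 group.

Step 4
Reactants: 7 methyl (1S,2R)-1-methyl-3-methylidene-2-(prop-2-en-1-yl)cyclohexane-1-carboxylate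
Product: 9 methyl (1S,2R)-2-(3-hydroxypropyl)-1-methyl-3-methylidenecyclohexane-1-carboxylate, via alkyldisiamylborane 8 (not isolated)
Conditions: Sia2BH (from BH3·THF and 2-methylbut-2-ene, 1.3 equiv), THF, 0 °C; then NaOH, H2O2, 0 °C → rt
Reagents that add atoms: hydrogen peroxide, OO
Why: Brown hydroboration–oxidation with a hindered dialkylborane is anti-Markovnikov and strongly prefers the monosubstituted vinyl group over the more hindered 1,1-disubstituted ring methylene.

Step 5
Reactants: 9 methyl (1S,2R)-2-(3-hydroxypropyl)-1-methyl-3-methylidenecyclohexane-1-carboxylate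
Product: 10 methyl (1S,2R)-1-methyl-3-methylidene-2-(3-oxopropyl)cyclohexane-1-carboxylate
Conditions: Dess–Martin periodinane, NaHCO3, CH2Cl2, 0 °C → rt
Reagents that add atoms: none
Why: Dess–Martin oxidation stops at the aldehyde under buffered, neutral conditions that leave the alkene and the ester untouched.

Step 6
Reactants: 10 methyl (1S,2R)-1-methyl-3-methylidene-2-(3-oxopropyl)cyclohexane-1-carboxylate; 11 methyl propiolate
Product: 12 methyl 4-hydroxy-6-[(1R,2S)-2-(methoxycarbonyl)-2-methyl-6-methylidenecyclohexyl]hex-2-ynoate (both carbinol epimers)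
Conditions: 11 (1.3 equiv), LiHMDS (1.25 equiv), THF, −78 °C; then 10, −78 °C; aq. NH4Cl at −78 °C
Reagents that add atoms: methyl propiolate (11), C#CC(=O)OC
Why: Acetylide addition to an aldehyde: lithiated methyl propiolate is weakly basic and nucleophilic at −78 °C, so it adds to the aldehyde without enolising it, and the new C8 carbinol centre is erased in step 7.

Step 7
Reactants: 12 methyl 4-hydroxy-6-[(1R,2S)-2-(methoxycarbonyl)-2-methyl-6-methylidenecyclohexyl]hex-2-ynoate
Product: 13 methyl (2E)-6-[(1R,2S)-2-(methoxycarbonyl)-2-methyl-6-methylidenecyclohexyl]-4-oxohex-2-enoate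
Conditions: DABCO (20 mol%), DMSO, rt
Reagents that add atoms: none
Why: Amine-catalysed redox isomerisation of a γ-hydroxy ynoate: deprotonation of the carbinol C–H gives an allenolate whose protonation and tautomerisation lead to the conjugated γ-oxo enoate, with the E isomer as the most stable geometry.

Step 8
Reactants: 13 methyl (2E)-6-[(1R,2S)-2-(methoxycarbonyl)-2-methyl-6-methylidenecyclohexyl]-4-oxohex-2-enoate
Product: 14 dimethyl 8-oxo-13,14,15,16,17-pentanorlabdane-12,19-dioate (trans-decalin, 5α-H, 9α-H, 10β-CH3, 4β-CO2Me)
Conditions: Fe(acac)3 (30 mol%), PhSiH3 (2.5 equiv), EtOH/(CH2OH)2 5:1, 0.01 M, 60 °C; then DBU (cat.), CH2Cl2, rt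
Reagents that add atoms: none
Why: An iron hydride formed from Fe(acac)3 and PhSiH3 transfers a hydrogen atom to C20 of the electron-rich 1,1-disubstituted alkene (Markovnikov), which creates the C20 methyl and a nucleophilic tertiary C10 radical; this adds to C9, and the resulting C11 α-ester radical is reduced by Fe(II) and protonated by ethanol, which returns Fe(III) (closest known reaction type: iron-hydride reductive olefin–enoate Giese coupling, here intramolecular). Ring B closes 6-exo-trig through a chair-like transition state; both alkene carbons are activated (C9 is β to the ester, C11 β to the ketone), so the kinetic preference for a six- over a seven-membered ring directs the attack to C9. At C10 the planar radical is shielded on its β face by the axial C4 methoxycarbonyl group, and the equatorial C5 tether reaches the α (equatorial) lobe, so the trans-fused decalin with the 10β-methyl should form. At C9 the alkene sits pseudo-equatorial in the chair, which places the acetate arm equatorial (9α-H); because C9 is α to the C8 ketone, DBU converges any 9-epimer to this isomer, which is expected to be the more stable one. The step needs hydrogen-atom transfer to the methylene in preference to the electron-poor enedione, and ring closure faster than reduction of the C10 radical; the polarity match of metal hydride and alkene, the doubly activated intramolecular acceptor and high dilution should secure both.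

Step 9
Reactants: 14 dimethyl 8-oxo-13,14,15,16,17-pentanorlabdane-12,19-dioate
Product: 15 dimethyl 13,14,15,16-tetranorlabd-8(17)-ene-12,19-dioate
Conditions: Zn, CH2Br2, TiCl4, THF, 0 °C (pre-formed reagent); then 14, CH2Cl2, rt
Reagents that add atoms: dibromomethane, BrCBr
Why: Takai–Lombardo methylenation converts the hindered, enolisable C8 ketone to the 8(17)-methylene without base, so C9 is not epimerised and neither ester is attacked.

Step 10
Reactants: 15 dimethyl 13,14,15,16-tetranorlabd-8(17)-ene-12,19-dioate
Product: 16 dimethyl 7α-hydroxy-13,14,15,16-tetranorlabd-8(17)-ene-12,19-dioate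
Conditions: SeO2 (0.5 equiv), t-BuOOH (3 equiv), CH2Cl2, 0 °C → rt
Reagents that add atoms: selenium dioxide (oxygen carrier), O=[Se]=O; tert-butyl hydroperoxide (terminal oxidant), CC(C)(C)OO
Why: Selenium dioxide allylic hydroxylation: the ene reaction at C17 removes the axial 7α-hydrogen of the ring methylene (preferred over the C9 methine), and the [2,3]-sigmatropic shift returns oxygen to C7 on the α face, away from the axial C20 methyl, to give the axial 7α-alcohol.

Step 11
Reactants: 16 dimethyl 7α-hydroxy-13,14,15,16-tetranorlabd-8(17)-ene-12,19-dioate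
Product: 17 methyl 7α-hydroxy-12-oxo-13,14,15,16-tetranorlabd-8(17)-en-19-oate
Conditions: DIBAL-H (2.3 equiv), CH2Cl2, −78 °C; MeOH, then Rochelle salt
Reagents that add atoms: none
Why: Low-temperature DIBAL-H reduction: after the first equivalent is consumed by the 7-OH, the unhindered C12 ester forms a tetrahedral aluminate that releases the aldehyde on work-up, while the axial neopentyl C19 ester is too hindered to react at −78 °C.

Step 12
Reactants: 17 methyl 7α-hydroxy-12-oxo-13,14,15,16-tetranorlabd-8(17)-en-19-oate; 18 2-(triphenylphosphoranylidene)propanal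
Product: 19 methyl (12E)-7α-hydroxy-14-oxo-15-norlabda-8(17),12-dien-19-oate
Conditions: 18 (1.5 equiv), toluene, 80 °C
Reagents that add atoms: 2-(triphenylphosphoranylidene)propanal (18), CC(C=O)=P(c1ccccc1)(c1ccccc1)c1ccccc1
Why: Wittig olefination with a stabilised α-methyl formyl ylide gives the E trisubstituted enal (C12=C13 with the C16 methyl), and the less electrophilic product enal does not react further.

Step 13
Reactants: 19 methyl (12E)-7α-hydroxy-14-oxo-15-norlabda-8(17),12-dien-19-oate
Product: 20 methyl 7α-hydroxylabda-8(17),12E,14-trien-19-oate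
Conditions: Ph3PCH3Br (3 equiv), KHMDS (2.8 equiv), THF, 0 °C; then 19, −78 → 0 °C
Reagents that add atoms: methyltriphenylphosphonium bromide, C[P+](c1ccccc1)(c1ccccc1)c1ccccc1.[Br-]
Why: Wittig methylenation of the enal carbonyl completes the 1,3-diene without changing the C12=C13 geometry; the 7-alkoxide formed with excess ylide is a spectator.

Step 14
Reactants: 20 methyl 7α-hydroxylabda-8(17),12E,14-trien-19-oate
Product: 21 7α-hydroxylabda-8(17),12E,14-trien-19-oic acid
Conditions: n-PrSLi (from n-PrSH and n-BuLi, 6 equiv), HMPA, rt; then cold 1 M HCl to pH 3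
Reagents that add atoms: none
Why: SN2 dealkylation of a hindered methyl ester by thiolate: the nucleophile attacks the O-methyl carbon and not the shielded axial carbonyl, so the C19 ester is cleaved under conditions that leave the diene and the allylic alcohol alone.

Step 15
Reactants: 21 7α-hydroxylabda-8(17),12E,14-trien-19-oic acid
Product: 23 7α-acetoxylabda-8(17),12E,14-trien-19-oic acid, via mixed acetic anhydride 22 (not isolated)
Conditions: Ac2O (5 equiv), pyridine, DMAP (cat.), CH2Cl2, rt; then H2O/THF, rt
Reagents that add atoms: acetic anhydride, CC(=O)OC(C)=O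
Why: DMAP-catalysed acetylation of the axial allylic 7α-alcohol; the mixed anhydride formed at the hindered carboxyl is hydrolysed at its acetyl carbonyl on aqueous work-up, which returns the free C19 acid.

**Compound list**

1 | methyl 3-oxocyclohex-1-ene-1-carboxylate | COC(=O)C1=CC(=O)CCC1 | starting material
2 | allyl bromide (3-bromoprop-1-ene) | C=CCBr | starting material
3 | diphenylbis{[(3R)-3-(methoxycarbonyl)cyclohex-1-en-1-yl]oxy}silane | COC(=O)[C@@H]1CCCC(O[Si](c2ccccc2)(c2ccccc2)OC2=C[C@@H](CCC2)C(=O)OC)=C1 | intermediate (not isolated)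
4 | methyl (1R,2S)-3-oxo-2-(prop-2-en-1-yl)cyclohexane-1-carboxylate (2,3-trans) | C=CC[C@@H]1C(=O)CCC[C@H]1C(=O)OC | intermediate
5 | methyl (1R,2S)-3-methylidene-2-(prop-2-en-1-yl)cyclohexane-1-carboxylate | C=CC[C@@H]1C(=C)CCC[C@H]1C(=O)OC | intermediate
6 | lithium ester enolate of 5 (C4 sp2, C5 unchanged) | C=CC[C@@H]1C(=C)CCCC1=C(OC)O[Li] | intermediate (not isolated)
7 | methyl (1S,2R)-1-methyl-3-methylidene-2-(prop-2-en-1-yl)cyclohexane-1-carboxylate (methyl trans to the allyl group) | C=CC[C@@H]1C(=C)CCC[C@]1(C)C(=O)OC | intermediate
8 | methyl (1S,2R)-2-{3-[bis(3-methylbutan-2-yl)boranyl]propyl}-1-methyl-3-methylidenecyclohexane-1-carboxylate | CC(C)C(C)B(CCC[C@@H]1C(=C)CCC[C@]1(C)C(=O)OC)C(C)C(C)C | intermediate (not isolated)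
9 | methyl (1S,2R)-2-(3-hydroxypropyl)-1-methyl-3-methylidenecyclohexane-1-carboxylate | OCCC[C@@H]1C(=C)CCC[C@]1(C)C(=O)OC | intermediate
10 | methyl (1S,2R)-1-methyl-3-methylidene-2-(3-oxopropyl)cyclohexane-1-carboxylate | O=CCC[C@@H]1C(=C)CCC[C@]1(C)C(=O)OC | intermediate
11 | methyl propiolate | C#CC(=O)OC | starting material
12 | methyl 4-hydroxy-6-[(1R,2S)-2-(methoxycarbonyl)-2-methyl-6-methylidenecyclohexyl]hex-2-ynoate (both carbinol epimers) | COC(=O)C#CC(O)CC[C@@H]1C(=C)CCC[C@]1(C)C(=O)OC | intermediate
13 | methyl (2E)-6-[(1R,2S)-2-(methoxycarbonyl)-2-methyl-6-methylidenecyclohexyl]-4-oxohex-2-enoate | COC(=O)/C=C/C(=O)CC[C@@H]1C(=C)CCC[C@]1(C)C(=O)OC | intermediate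
14 | dimethyl 8-oxo-13,14,15,16,17-pentanorlabdane-12,19-dioate (5α-H, 9α-H, 10β-CH3, 4β-CO2Me) | COC(=O)C[C@H]1C(=O)CC[C@@H]2[C@]1(C)CCC[C@]2(C)C(=O)OC | intermediate
15 | dimethyl 13,14,15,16-tetranorlabd-8(17)-ene-12,19-dioate | COC(=O)C[C@H]1C(=C)CC[C@@H]2[C@]1(C)CCC[C@]2(C)C(=O)OC | intermediate
16 | dimethyl 7α-hydroxy-13,14,15,16-tetranorlabd-8(17)-ene-12,19-dioate | COC(=O)C[C@H]1C(=C)[C@H](O)C[C@@H]2[C@]1(C)CCC[C@]2(C)C(=O)OC | intermediate
17 | methyl 7α-hydroxy-12-oxo-13,14,15,16-tetranorlabd-8(17)-en-19-oate | O=CC[C@H]1C(=C)[C@H](O)C[C@@H]2[C@]1(C)CCC[C@]2(C)C(=O)OC | intermediate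
18 | 2-(triphenylphosphoranylidene)propanal | CC(C=O)=P(c1ccccc1)(c1ccccc1)c1ccccc1 | starting material
19 | methyl (12E)-7α-hydroxy-14-oxo-15-norlabda-8(17),12-dien-19-oate | O=C/C(C)=C/C[C@H]1C(=C)[C@H](O)C[C@@H]2[C@]1(C)CCC[C@]2(C)C(=O)OC | intermediate
20 | methyl 7α-hydroxylabda-8(17),12E,14-trien-19-oate | C=C/C(C)=C/C[C@H]1C(=C)[C@H](O)C[C@@H]2[C@]1(C)CCC[C@]2(C)C(=O)OC | intermediate
21 | 7α-hydroxylabda-8(17),12E,14-trien-19-oic acid | C=C/C(C)=C/C[C@H]1C(=C)[C@H](O)C[C@@H]2[C@]1(C)CCC[C@]2(C)C(=O)O | intermediate
22 | acetic 7α-acetoxylabda-8(17),12E,14-trien-19-oic anhydride | C=C/C(C)=C/C[C@H]1C(=C)[C@H](OC(C)=O)C[C@@H]2[C@]1(C)CCC[C@]2(C)C(=O)OC(C)=O | intermediate (not isolated)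
23 | 7α-acetoxylabda-8(17),12E,14-trien-19-oic acid (CNP0135450.1) | C=C/C(C)=C/C[C@H]1C(=C)[C@H](OC(C)=O)C[C@@H]2[C@]1(C)CCC[C@]2(C)C(=O)O | target

**Step count and risks**

Total step count: 15. Longest linear sequence: 15 steps (1 → 23).

Steps most likely to fail:

1. Step 8 (key step). Reduction of the C10 radical or of the oxo-enoate by the iron hydride/silane system may outrun ring closure, or attack through the β lobe may erode the trans-fusion. Fallback, setting out from 13 and returning at 14: one equivalent of HBr in CH2Cl2 at −78 °C should add in the Markovnikov sense to the ring methylene, which reacts through a tertiary cation far faster than the electron-poor enedione, to give the tertiary bromide F1. Slow addition of Bu3SnH with AIBN in benzene at 80 °C then generates the same C10 radical by bromine abstraction. The hydrogen-donor concentration is set by the addition rate and no metal hydride meets the enedione. The 6-exo Giese closure followed by the same DBU equilibration should deliver 14.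

2. Step 1. Enantio-induction may be insufficient for an enone whose β-substituent is an ester, or proton transfer between the released enolate and the product may erode regio- and diastereocontrol during allylation. Fallback, setting out from 1 and returning at 7: copper-catalysed asymmetric conjugate addition of Me2Zn (chiral NHC or peptide-phosphine ligand) forms the C4 quaternary centre directly. The zinc enolate is allylated in the same flask with allyl iodide to give the keto ester F2 together with its C5 epimer, which is separated by chromatography and recycled by base equilibration. Takai–Lombardo methylenation of F2 then gives 7. This path has weaker control at C5, which is why it is the reserve.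

3. Step 10. Over-oxidation to the 7-ketone or competing attack at the C9 methine may lower the return of the 7α-alcohol. Fallback, setting out from 14 and returning at 16: kinetic enolisation of 14 with LDA in the presence of Et3SiCl at −78 °C gives the Δ7 triethylsilyl enol ether F3. Rubottom oxidation (mCPBA, NaHCO3, CH2Cl2, 0 °C) from the α face, opposite the axial C20 methyl, with silyl migration gives the 7α-silyloxy ketone F4. Takai–Lombardo methylenation gives the silyl ether F5, and HF·pyridine in THF releases 16.

**Further compounds**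

F1 | step 8 | methyl (2E)-6-[6-bromo-2-(methoxycarbonyl)-2,6-dimethylcyclohexyl]-4-oxohex-2-enoate (C4 and C5 as in 13, both C10 epimers) | COC(=O)/C=C/C(=O)CC[C@@H]1C(C)(Br)CCC[C@]1(C)C(=O)OC
F2 | step 1 | methyl (1S,2S)-1-methyl-3-oxo-2-(prop-2-en-1-yl)cyclohexane-1-carboxylate | C=CC[C@@H]1C(=O)CCC[C@]1(C)C(=O)OC
F3 | step 10 | dimethyl 8-(triethylsilyloxy)-13,14,15,16,17-pentanorlabd-7-ene-12,19-dioate | COC(=O)C[C@H]1C(O[Si](CC)(CC)CC)=CC[C@@H]2[C@]1(C)CCC[C@]2(C)C(=O)OC
F4 | step 10 | dimethyl 8-oxo-7α-(triethylsilyloxy)-13,14,15,16,17-pentanorlabdane-12,19-dioate | COC(=O)C[C@H]1C(=O)[C@H](O[Si](CC)(CC)CC)C[C@@H]2[C@]1(C)CCC[C@]2(C)C(=O)OC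
F5 | step 10 | dimethyl 7α-(triethylsilyloxy)-13,14,15,16-tetranorlabd-8(17)-ene-12,19-dioate | COC(=O)C[C@H]1C(=C)[C@H](O[Si](CC)(CC)CC)C[C@@H]2[C@]1(C)CCC[C@]2(C)C(=O)OC
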